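The runs were computed with constants of no real substance; the scatter is artificial.

There was one question, and it stands below with the charges and the readings.

| setting | epsilon | theta | eta | flask |
|---|---|---|---|---|
| substrate | 0.025 M | 0.038 M | 0.050 M | 0.050 M |
| enzyme | 0.05 mol% | 0.05 mol% | 0.05 mol% | 0.05 mol% |
| added ligand | 27 µM | 27 µM | 54 µM | 27 µM |
| remark | run made earlier | run made earlier | run made earlier |  |
- epsilon (time / h: product / %): 0.833: 57.7; 2.50: 93.9; 4.00: 99.2; 6.00: 100.4
- theta (time / h: product / %): 0.500: 38.6; 1.33: 83.7; 3.00: 99.3; 6.00: 100.0
- eta (time / h: product / %): 0.833: 48.0; 2.50: 97.2; 4.00: 100.2; 6.00: 98.9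

(readings scatter by 1 percentage point)
- apparent order in enzyme when 5.0% of the substrate are converted (percent change of the rate of making product for one percent more enzyme charged)


The enzyme charged is substrate times loading: 12.5 µM in epsilon, and 25.0 µM in both eta and the flask. I read the first two rows of epsilon and eta as a first-order fall of substrate, which gave 1.16 /h and 1.75 /h. Per enzyme charged, eta, with twice the ligand of epsilon and also twice its substrate, ran slower by a factor 1.33. Two settings differ here, but I put the whole factor down to the ligand as a supposition: added ligand holds enzyme idle, and rate follows free enzyme.

Let K be held enzyme over free enzyme times free ligand. With free ligand taken as the charge, that factor gave 17900 /M. Subtracting the held enzyme left free ligand of 22.9 µM in epsilon and 41.7 µM in eta. Going round again gave 28800 /M. This K, the holding constant, is a rough reading, since it rests on a substrate remainder in eta of 2.80% read with a scatter of 1 percentage point.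

In the flask, free ligand came to 16.1 µM on the first round, and putting that back gave held enzyme h = 7.90 µM. Write E for enzyme charged, C for free enzyme, L for free ligand and L₀ for the ligand charge. With substrate held fixed and rate following C, differentiating the balances gives the order as E·L₀/(E·L + h·C), which I reckoned at 1.10 for the flask.

The forecast differed: it said 0.8, reasoning that “If ligand is needed to activate the enzyme and binds tightly, extra enzyme is partly unligated”.

The flask gave 1.1, higher than the forecast.

    enzyme + added ligand ⇌ idle complex, settled at all times (K = 32000 /M)
    substrate + enzyme → product + enzyme, rate k2*[substrate]*[enzyme]/(1 + ([substrate]/Km2) + ([substrate]/Ksi2)^2) (0.0864 M, 29.9 mM, k = 61.0 /M/s)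
    2 enzyme → spent catalyst (k = 2.87 /M/s)

In the flask at 0.800 h, enzyme at 53.5%, idle complex (an off-cycle form) at 32.4% and added ligand at 70.0% of its charge make K 32000 /M. On theta, with 19.0 µM enzyme, two rounds took free ligand to 18.7 µM, then 20.4 µM, and with my reading of K epsilon's first-order constant scaled to 1.84 /h, where theta's readings give 1.60 /h. In the flask, product formed from substrate with half of its turnover up to 8.00 h done by 0.624 h and >99.9% of it by 4.00 h. Enzyme meanwhile went in pairs to spent catalyst, which stood at 59.7% of the catalyst charged after 8.00 h, with substrate at 0%.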